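**Retrosynthetic overview**

1. Meridianin F (17) ⇐ N1-detosylation and SNAr amination at pyrimidine C2 (through the sulfone) ⇐ N-tosyl 2-(methylthio)pyrimidinyl indole 14.
2. 14 ⇐ cut N1–C7a and C3–C3a of the pyrrole ring: 4,5-dibromobenzyne (from silyl triflate 6) plus tosylamido ketone 11, then loss of water.
3. Feature used: in the benzo ring C3a–C4–C5(Br)–C6(Br)–C7–C7a the bromines at C5 and C6 are mirror images across the line through the midpoints of C3a–C7a and C5–C6. The aryne C3a≡C7a is therefore symmetric, and N1 and C3 may add to either end with the same result.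
4. 6 ⇐ 3,4-dibromophenol (ortho-iodination, O-silylation, I/Li exchange–retro-Brook–triflation); 11 ⇐ 4-acetyl-2-(methylthio)pyrimidine (α-bromination, alkylation of BocNHTs, Boc removal).
5. Ring order: the benzene and pyrimidine rings are bought; the pyrrole ring is the only ring made (step 7).

Key step: step 7

Remark: the target SMILES has no stereocentre, so the request for a single enantiomer needs no stereocontrol. The one stereocentre on the route (C3 of hydroxyindoline 13) forms racemic and is erased by dehydration.

**Route**

Step 1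
Reactants: 1 3,4-dibromophenol
Product: 2 4,5-dibromo-2-iodophenol
Conditions: NIS (1.0 equiv), TsOH·H2O (10 mol%), MeCN, 0 °C → rt
Reagents that add atoms: N-iodosuccinimide, O=C1CCC(=O)N1I
Why: Electrophilic aromatic iodination of a para-blocked phenol should go to the free ortho carbon C6 (unhindered, para to the C3 bromine) rather than to C2, which is squeezed between OH and Br.

Step 2
Reactants: 2 4,5-dibromo-2-iodophenol
Product: 3 (4,5-dibromo-2-iodophenoxy)trimethylsilane
Conditions: HMDS (0.7 equiv), THF, 65 °C; volatiles removed in vacuo, crude used directly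
Reagents that add atoms: hexamethyldisilazane, C[Si](C)(C)N[Si](C)(C)C
Why: O-silylation of a phenol with HMDS gives only ammonia as by-product, so the moisture-sensitive aryl silyl ether can be carried on without purification.

Step 3
Reactants: 3 (4,5-dibromo-2-iodophenoxy)trimethylsilane
Product: 6 4,5-dibromo-2-(trimethylsilyl)phenyl trifluoromethanesulfonate, via [4,5-dibromo-2-(trimethylsilyloxy)phenyl]lithium 4 (not isolated), via lithium 4,5-dibromo-2-(trimethylsilyl)phenoxide 5 (not isolated)
Conditions: n-BuLi (1.05 equiv), THF, −100 °C; then Tf2O (1.2 equiv), −100 → −78 °C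
Reagents that add atoms: trifluoromethanesulfonic anhydride, O=S(=O)(OS(=O)(=O)C(F)(F)F)C(F)(F)F
Why: Iodine–lithium exchange is much faster than bromine–lithium exchange at −100 °C, the ortho-lithiated silyl ether undergoes the anionic 1,3-O→C silyl shift (retro-Brook rearrangement) and the lithium phenoxide is O-triflated in the same flask; no bromine sits ortho to the carbanion, so no aryne can form here.

Step 4
Reactants: 7 1-[2-(methylthio)pyrimidin-4-yl]ethanone
Product: 8 2-bromo-1-[2-(methylthio)pyrimidin-4-yl]ethanone
Conditions: Br2 (1.0 equiv), 33% HBr in AcOH, rt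
Reagents that add atoms: bromine, BrBr
Why: Acid-catalysed enolisation and bromination of the enol (α-halogenation of a methyl ketone) should stop at the monobromide because the first bromine slows further enolisation, while the acidic medium keeps the weakly nucleophilic heteroaryl thioether out of the reaction.

Step 5
Reactants: 8 2-bromo-1-[2-(methylthio)pyrimidin-4-yl]ethanone; 9 tert-butyl tosylcarbamate (BocNHTs)
Product: 10 tert-butyl N-[2-(2-(methylthio)pyrimidin-4-yl)-2-oxoethyl]-N-tosylcarbamate
Conditions: K2CO3 (1.5 equiv), DMF, 0 °C → rt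
Reagents that add atoms: none
Why: SN2 displacement of the activated α-bromide by the potassium salt of the N-acyl sulfonamide (Gabriel-type alkylation) delivers nitrogen exactly once and so avoids the double alkylation that free tosylamide risks.

Step 6
Reactants: 10 tert-butyl N-[2-(2-(methylthio)pyrimidin-4-yl)-2-oxoethyl]-N-tosylcarbamate
Product: 11 4-methyl-N-[2-(2-(methylthio)pyrimidin-4-yl)-2-oxoethyl]benzenesulfonamide
Conditions: TFA, CH2Cl2, 0 °C → rt
Reagents that add atoms: none
Why: Acidolysis of the tert-butyl carbamate (loss of isobutene and CO2) unmasks the acidic sulfonamide N–H without affecting ketone, thioether or pyrimidine.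

Step 7
Reactants: 6 4,5-dibromo-2-(trimethylsilyl)phenyl trifluoromethanesulfonate (1.4 equiv); 11 4-methyl-N-[2-(2-(methylthio)pyrimidin-4-yl)-2-oxoethyl]benzenesulfonamide
Product: 14 5,6-dibromo-3-[2-(methylthio)pyrimidin-4-yl]-1-tosylindole, via 4,5-dibromobenzyne 12 (not isolated), via 5,6-dibromo-3-[2-(methylthio)pyrimidin-4-yl]-1-tosylindolin-3-ol 13 (not isolated)
Conditions: CsF (3 equiv), MeCN, rt; filter, evaporate; then TsOH·H2O, PhMe, 90 °C
Reagents that add atoms: none
Why: Fluoride attacks silicon in 6 and 1,2-elimination of triflate releases the symmetric aryne 12; the caesium salt of sulfonamide 11 adds through nitrogen (N1–C7a) and the ortho aryl anion so formed attacks the neighbouring pyrimidinyl ketone (C3–C3a) to give the tertiary alkoxide of 13, which is protonated by the next molecule of 11. The closest known reaction type is the aryne heteroannulation of α-amino ketones, an aryne variant of the Bischler indole synthesis that rests on N-arylation of sulfonamides by fluoride-generated arynes. The pyrrole ring (N1–C2–C3–C3a–C7a) closes by 5-exo-trig addition of the aryl carbanion to the C=O group, and acid-catalysed loss of water from the benzylic tertiary alcohol 13 is driven by aromatisation to the indole. The only stereocentre formed (C3 of 13) is racemic and vanishes on dehydration, so no stereocontrol is involved. The step needs N-arylation ahead of C- or O-arylation of the enolisable ketone and ahead of aryne capture by the thioether or the ring nitrogens, which the acidic and, once deprotonated, strongly nucleophilic sulfonamide N–H secures, while regiochemistry cannot arise because both aryne carbons are equivalent. The aryl C–Br bonds are inert to fluoride, and the electron-poor ketone is a fast internal trap for the aryl anion, which should limit simple protonation to the open N-aryl sulfonamide.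

Step 8
Reactants: 14 5,6-dibromo-3-[2-(methylthio)pyrimidin-4-yl]-1-tosylindole
Product: 15 5,6-dibromo-3-[2-(methylsulfonyl)pyrimidin-4-yl]-1-tosylindole
Conditions: mCPBA (2.3 equiv), CH2Cl2, 0 °C → rt
Reagents that add atoms: meta-chloroperoxybenzoic acid, O=C(OO)c1cccc(Cl)c1
Why: Peracid oxidation of the thioether to the sulfone should be much faster than any oxidation of the N-sulfonylated, electron-poor indole or of the pyrimidine nitrogens, and it turns the 2-substituent into a good leaving group.

Step 9
Reactants: 15 5,6-dibromo-3-[2-(methylsulfonyl)pyrimidin-4-yl]-1-tosylindole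
Product: 17 Meridianin F, via 4-(5,6-dibromo-1-tosylindol-3-yl)pyrimidin-2-amine 16 (not isolated)
Conditions: NH3 (0.5 M in 1,4-dioxane, excess), sealed tube, 80 °C; then 2 M aq NaOH, MeOH, 65 °C
Reagents that add atoms: ammonia, N
Why: SNAr displacement of methanesulfinate from the 2-sulfonylpyrimidine by ammonia installs the amino group, and base then cleaves the N-sulfonyl indole at sulfur, the indolide leaving group being stabilised by the 3-pyrimidinyl substituent, while the unactivated aryl bromides stay untouched.

**Compound list**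

1 | 3,4-dibromophenol | Oc1ccc(Br)c(Br)c1 | starting material
2 | 4,5-dibromo-2-iodophenol | Oc1cc(Br)c(Br)cc1I | intermediate
3 | (4,5-dibromo-2-iodophenoxy)trimethylsilane | C[Si](C)(C)Oc1cc(Br)c(Br)cc1I | intermediate
4 | [4,5-dibromo-2-(trimethylsilyloxy)phenyl]lithium (not isolated) | [Li]c1cc(Br)c(Br)cc1O[Si](C)(C)C | intermediate
5 | lithium 4,5-dibromo-2-(trimethylsilyl)phenoxide (not isolated) | [Li+].[O-]c1cc(Br)c(Br)cc1[Si](C)(C)C | intermediate
6 | 4,5-dibromo-2-(trimethylsilyl)phenyl trifluoromethanesulfonate | C[Si](C)(C)c1cc(Br)c(Br)cc1OS(=O)(=O)C(F)(F)F | intermediate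
7 | 1-[2-(methylthio)pyrimidin-4-yl]ethanone | CSc1nccc(C(C)=O)n1 | starting material
8 | 2-bromo-1-[2-(methylthio)pyrimidin-4-yl]ethanone | CSc1nccc(C(=O)CBr)n1 | intermediate
9 | tert-butyl tosylcarbamate (BocNHTs) | Cc1ccc(S(=O)(=O)NC(=O)OC(C)(C)C)cc1 | starting material
10 | tert-butyl N-[2-(2-(methylthio)pyrimidin-4-yl)-2-oxoethyl]-N-tosylcarbamate | CSc1nccc(C(=O)CN(C(=O)OC(C)(C)C)S(=O)(=O)c2ccc(C)cc2)n1 | intermediate
11 | 4-methyl-N-[2-(2-(methylthio)pyrimidin-4-yl)-2-oxoethyl]benzenesulfonamide | CSc1nccc(C(=O)CNS(=O)(=O)c2ccc(C)cc2)n1 | intermediate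
12 | 4,5-dibromobenzyne (not isolated) | BrC1=CC#CC=C1Br | intermediate
13 | 5,6-dibromo-3-[2-(methylthio)pyrimidin-4-yl]-1-tosylindolin-3-ol, racemic (not isolated) | CSc1nccc(C2(O)CN(S(=O)(=O)c3ccc(C)cc3)c3cc(Br)c(Br)cc32)n1 | intermediate
14 | 5,6-dibromo-3-[2-(methylthio)pyrimidin-4-yl]-1-tosylindole | CSc1nccc(-c2cn(S(=O)(=O)c3ccc(C)cc3)c3cc(Br)c(Br)cc23)n1 | intermediate
15 | 5,6-dibromo-3-[2-(methylsulfonyl)pyrimidin-4-yl]-1-tosylindole | CS(=O)(=O)c1nccc(-c2cn(S(=O)(=O)c3ccc(C)cc3)c3cc(Br)c(Br)cc23)n1 | intermediate
16 | 4-(5,6-dibromo-1-tosylindol-3-yl)pyrimidin-2-amine (not isolated) | Nc1nccc(-c2cn(S(=O)(=O)c3ccc(C)cc3)c3cc(Br)c(Br)cc23)n1 | intermediate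
17 | Meridianin F, 4-(5,6-dibromo-1H-indol-3-yl)pyrimidin-2-amine | Nc1nccc(-c2c[nH]c3cc(Br)c(Br)cc23)n1 | target

**Step count**

Total steps: 9. Longest linear sequence: 6 steps (1 → 2 → 3 → 6 → 14 → 15 → 17); the ketone arm (7 → 8 → 10 → 11) joins at step 7 and is equally long.

**Steps most likely to fail**

Step 7. The aryne may be intercepted by the thioether sulfur or a pyrimidine nitrogen, the aryl anion may be quenched by proton transfer before it closes onto the ketone, or ionisation of the carbinol next to the electron-poor pyrimidine may be too slow for clean dehydration. The fallback sets out from 8 and returns at 14, and uses no aryne. 3,4-Dibromoaniline is tosylated (TsCl, pyridine, CH2Cl2) to N-(3,4-dibromophenyl)-4-methylbenzenesulfonamide F1. This is N-alkylated with bromoketone 8 (K2CO3, acetone, rt) to N-(3,4-dibromophenyl)-4-methyl-N-[2-(2-(methylthio)pyrimidin-4-yl)-2-oxoethyl]benzenesulfonamide F2. Bischler-type Friedel–Crafts cyclodehydration of F2 (Eaton's reagent, 60–80 °C) should close C3–C3a at the unhindered ortho carbon para to bromine and give 14 directly. The N–aryl bond is bought with the aniline, and the protonated pyrimidinyl ketone is electrophilic enough to offset the bromine-deactivated ring. Any 4,5-dibromo isomer from closure between N and Br would be removed by chromatography.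

Step 3. Bromine–lithium exchange, halogen scrambling between aryllithium and aryl bromide, or butylation may compete with the iodine–lithium exchange and erode the dibromo pattern, and the silyl shift may be incomplete before triflation. The fallback sets out from 3 and returns at 6, and replaces lithium and the anionic silyl migration by a magnesium exchange with external C-silylation. Treatment of 3 with i-PrMgCl·LiCl (THF, −40 °C), which exchanges aryl iodides but not aryl bromides, gives [4,5-dibromo-2-(trimethylsilyloxy)phenyl]magnesium chloride F3. Trapping with TMSCl (−40 °C → rt) gives [4,5-dibromo-2-(trimethylsilyl)phenoxy]trimethylsilane F4. K2CO3 in MeOH cleaves only the O–Si bond to 4,5-dibromo-2-(trimethylsilyl)phenol F5, and Tf2O/pyridine (CH2Cl2, 0 °C) then gives 6.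

Step 4. Over-bromination to the dibromomethyl ketone or halogenation and oxidation at sulfur may consume the ketone. The fallback sets out from 7 and returns at 11, and introduces nitrogen by a Neber rearrangement instead of halogen displacement. Ketone 7 is condensed with NH2OH·HCl/NaOAc (EtOH) to 1-[2-(methylthio)pyrimidin-4-yl]ethanone oxime F6, which is O-sulfonylated (TsCl, pyridine, 0 °C) to 1-[2-(methylthio)pyrimidin-4-yl]ethanone O-tosyl oxime F7. KOEt in EtOH at 0 °C induces the Neber rearrangement to 4-(2H-azirin-3-yl)-2-(methylthio)pyrimidine F8, which is opened in the same pot with aqueous HCl to 2-amino-1-[2-(methylthio)pyrimidin-4-yl]ethanone hydrochloride F9. N-Sulfonylation of F9 (TsCl, Et3N, CH2Cl2, 0 °C) gives 11, so that steps 4–6 are bypassed.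

**Further compounds**

F1 | step 7 | N-(3,4-dibromophenyl)-4-methylbenzenesulfonamide | Cc1ccc(S(=O)(=O)Nc2ccc(Br)c(Br)c2)cc1
F2 | step 7 | N-(3,4-dibromophenyl)-4-methyl-N-[2-(2-(methylthio)pyrimidin-4-yl)-2-oxoethyl]benzenesulfonamide | CSc1nccc(C(=O)CN(c2ccc(Br)c(Br)c2)S(=O)(=O)c2ccc(C)cc2)n1
F3 | step 3 | [4,5-dibromo-2-(trimethylsilyloxy)phenyl]magnesium chloride | Cl[Mg]c1cc(Br)c(Br)cc1O[Si](C)(C)C
F4 | step 3 | [4,5-dibromo-2-(trimethylsilyl)phenoxy]trimethylsilane | C[Si](C)(C)Oc1cc(Br)c(Br)cc1[Si](C)(C)C
F5 | step 3 | 4,5-dibromo-2-(trimethylsilyl)phenol | Oc1cc(Br)c(Br)cc1[Si](C)(C)C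
F6 | step 4 | 1-[2-(methylthio)pyrimidin-4-yl]ethanone oxime | CSc1nccc(C(C)=NO)n1
F7 | step 4 | 1-[2-(methylthio)pyrimidin-4-yl]ethanone O-tosyl oxime | CSc1nccc(C(C)=NOS(=O)(=O)c2ccc(C)cc2)n1
F8 | step 4 | 4-(2H-azirin-3-yl)-2-(methylthio)pyrimidine | CSc1nccc(C2=NC2)n1
F9 | step 4 | 2-amino-1-[2-(methylthio)pyrimidin-4-yl]ethanone hydrochloride | CSc1nccc(C(=O)CN)n1.Cl
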